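(Readings and results were computed for substances that don't exist, noise included.)

If you divide what a substrate was charged with by what is left and take the natural logarithm, you have the lifetimes that substrate has spent, read straight from one row of a table.

| flask | left-handed substrate | right-handed substrate | coupling partner | free catalyst | remark | time |
|---|---|---|---|---|---|---|
| theta | 0.023 M | 0.023 M | 1.2 equiv | 15 mol% | the very flask that is asked about, followed so far |  |
| eta | 0.023 M | 0.023 M | 0.80 equiv | 15 mol% | run made earlier |  |
| flask | 0.023 M | 0.023 M | 1.20 equiv | 15 mol% |  | 3.0 min |

- whether the excess of right-handed substrate over left-handed substrate among what is left of the two reaches 80 % by 3.0 min (yes / no)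
- the highest excess of right-handed substrate over left-handed substrate among what is left of the two up to 3.0 min

- free catalyst is single-handed; left-handed substrate and right-handed substrate are mirror images of each other, charged as a racemate, each of them at the stated concentration
- steps under discussion: coupling partner <-> dormant form; free catalyst + left-handed substrate <-> catalyst intermediate A; coupling partner + catalyst intermediate B -> free catalyst + right-handed product; coupling partner + catalyst intermediate A -> free catalyst + left-handed product; free catalyst -> spent catalyst; free catalyst + right-handed substrate <-> catalyst intermediate B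

| run | time / s | right-handed substrate / % | left-handed substrate / % |
|---|---|---|---|
| theta | 10.0 | 47.2 | 43.5 |
| theta | 15.0 | 46.4 | 41.6 |
| theta | 25.0 | 45.4 | 38.8 |
| theta | 30.0 | 45.7 | 39.4 |
| theta | 40.0 | 45.8 | 36.9 |
| theta | 50.0 | 44.8 | 36.3 |
| eta | 10.0 | 48.0 | 45.4 |
| eta | 12.0 | 47.3 | 43.7 |
| eta | 20.0 | 47.5 | 43.8 |
| eta | 30.0 | 46.5 | 41.5 |
| eta | 40.0 | 46.5 | 40.8 |
| eta | 60.0 | 46.2 | 39.1 |
| eta | 80.0 | 45.7 | 37.6 |

(readings scatter by 0.5 percentage points)

Each substrate starts at 50 % on this scale. In the last row of the theta run, left-handed substrate at 36.3 % has spent 0.320 lifetimes and right-handed substrate at 44.8 % has spent 0.110. The quotient is 2.92: lifetimes of left-handed substrate spent per lifetime of right-handed substrate, the selectivity factor. The last row of the eta run, with less coupling partner, reads 3.17, close to it within the scatter, so you can carry the theta reading.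

An excess of 80 % means right-handed over left-handed substrate by a factor of 9.00. Each lifetime of left-handed substrate widens the logarithm of that factor by 0.657, one less the reciprocal of the selectivity factor, so left-handed substrate must spend 3.34 lifetimes.

Now read down the theta run: from 15.0 s to 50.0 s, left-handed substrate spends 0.234 min⁻¹. My own reckoning continues that pace to 3.0 min and reaches 0.826 lifetimes, fewer than the need. So I say no, with a top of 26.5 %.

The forecast says no with a top of 17 %, lower than mine, on the ground “The excess rises steadily”.

The flask gives no and a top of 17.9 %.

    coupling partner ⇌ dormant form (K = 0.390, k = 0.0170 s⁻¹)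
    free catalyst + left-handed substrate ⇌ catalyst intermediate A (K = 36.0 L mol⁻¹, k = 1100 L mol⁻¹ s⁻¹)
    coupling partner + catalyst intermediate B → free catalyst + right-handed product (k = 3.10 L mol⁻¹ s⁻¹)
    coupling partner + catalyst intermediate A → free catalyst + left-handed product (k = 8.30 L mol⁻¹ s⁻¹)
    free catalyst → spent catalyst (k = 0.0290 s⁻¹)
    free catalyst + right-handed substrate ⇌ catalyst intermediate B (K = 26.0 L mol⁻¹, k = 1000 L mol⁻¹ s⁻¹)

At 3.00 min the asked flask keeps 61 % of its left-handed substrate, which is 0.500 lifetimes, fewer than my straight line reached, with spent catalyst at 91.7 %. The carried factor turns that count into 16.3 %. The neighbouring flask with 4.80 equiv of coupling partner keeps 11 % of its left-handed substrate, which is 2.25 lifetimes, still fewer than the need. The same factor turns that count into 62.9 %, and the top of that flask is 67.2 %.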